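The plan opens ring B of the bicyclo[3.3.1]nonane (C1–C8–C7–C6–C5–C9) at C5–C6 and takes the C7 side chain off at C7–C1′. Two features make this possible. C5 is the carbon flanked by the C4 and C9 carbonyl groups of the aroyl trione, so one-electron oxidation of the enolate places a radical there. C6/C7 can enter as the terminal alkene of a reverse-prenyl group that C1 already holds through C8. A single mediated anodic step then closes ring B and allylates C7, with C1 dictating C5 and C7. Its substrate is a (6S)-dearomatised aroylphloroglucinol carrying but-2-enyl groups as latent prenyls and a dipivalate-protected catechol.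

Key step: step 7

Remarks on the chemistry
- Numbering: bicyclic compounds use the numbering of the target core (C1 and C5 bridgeheads, C2–C3–C4 aroyl trione bridge, C6–C7–C8 bridge with C8 = CMe2, C9 ketone). In the monocyclic dienones the quaternary carbon is C6 (later C1) and the alkyl-bearing enol carbon is C4 (later C5).
- Latent prenyls: a prenyl group on the quaternary carbon would offer the C5 radical a 5-exo closure to a tertiary radical, the usual course of oxidised C-prenylated acylphloroglucinols. An allyl group would offer a second free CH2 terminus for 6-endo closure. (E)-But-2-enyl groups have neither, are less prone to chroman formation with the neighbouring enols, and become prenyl in the same metathesis that finishes C7.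
- Catechol protection: pivalates should survive the Friedel–Crafts step, NaH, 100 °C, the electrolysis and the Ru catalyst, and leave with carbonate in methanol. Aryl silyl ethers would not survive the acylation.
- Quaternary centre: it is made by O-prenylation and Claisen rearrangement and obtained as one enantiomer by resolution. No catalytic asymmetric reverse prenylation of an acylphloroglucinol is relied on.
- Assumption: commercial crotyl bromide is E-enriched; minor Z isomers may be carried along because step 8 erases the alkene geometry.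

Step 1
Reactants: 1 3,4-dihydroxybenzoic acid
Product: 2 3,4-bis(pivaloyloxy)benzoic acid
Conditions: PivCl (2.5 equiv), 2 M aq NaOH/THF, 0 °C, pH 10–11; then HCl to pH 2
Reagents that add atoms: pivaloyl chloride, CC(C)(C)C(=O)Cl
Why: Schotten–Baumann acylation esterifies the two phenoxides while the carboxylate stays as its salt, giving a catechol protection fit for every later step.

Step 2
Reactants: 2 3,4-bis(pivaloyloxy)benzoic acid; 3 phloroglucinol
Product: 5 [3,4-bis(pivaloyloxy)phenyl](2,4,6-trihydroxyphenyl)methanone, via acid chloride 4 (not isolated)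
Conditions: (COCl)2, cat. DMF, CH2Cl2, rt, evaporate; then 3, AlCl3 (3.5 equiv), PhNO2, rt; aq HCl quench
Reagents that add atoms: none
Why: Friedel–Crafts acylation of the very electron-rich phloroglucinol should stop after one acyl group because the ketone deactivates the ring, and the electron-poor aryl pivalates should not undergo Fries migration at room temperature.

Step 3
Reactants: 5 [3,4-bis(pivaloyloxy)phenyl](2,4,6-trihydroxyphenyl)methanone; 6 (E)-1-bromobut-2-ene (crotyl bromide)
Product: 7 {3,5-di[(E)-but-2-enyl]-2,4,6-trihydroxyphenyl}[3,4-bis(pivaloyloxy)phenyl]methanone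
Conditions: NaH (2.2 equiv), PhMe, 0 °C; 6 (2.1 equiv), 0 °C → rt
Reagents that add atoms: none
Why: C-alkylation of a sodium phenoxide ion pair in a non-polar solvent, where the cation shields the oxygens, should place the primary allylic carbon on the only two nucleophilic ring carbons (C3 and C5), and the non-nucleophilic base leaves the pivalates untouched.

Step 4
Reactants: 7 {3,5-di[(E)-but-2-enyl]-2,4,6-trihydroxyphenyl}[3,4-bis(pivaloyloxy)phenyl]methanone; 8 3-methylbut-2-en-1-ol (prenol)
Product: 9 {3,5-di[(E)-but-2-enyl]-2,6-dihydroxy-4-[(3-methylbut-2-enyl)oxy]phenyl}[3,4-bis(pivaloyloxy)phenyl]methanone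
Conditions: PPh3, DIAD, THF, 0 °C → rt
Reagents that add atoms: none
Why: Mitsunobu etherification is O-selective and should take the 4-OH, the most acidic hydroxyl and the only one not hydrogen-bonded to the ketone.

Step 5
Reactants: 9 {3,5-di[(E)-but-2-enyl]-2,6-dihydroxy-4-[(3-methylbut-2-enyl)oxy]phenyl}[3,4-bis(pivaloyloxy)phenyl]methanone
Product: 10 rac-2-[3,4-bis(pivaloyloxy)benzoyl]-4,6-di[(E)-but-2-enyl]-3,5-dihydroxy-6-(2-methylbut-3-en-2-yl)cyclohexa-2,4-dien-1-one
Conditions: PhMe, 100 °C, sealed tube, Ar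
Reagents that add atoms: none
Why: In this aromatic ortho-Claisen rearrangement the [3,3] shift turns the O-prenyl group into a C-bound 1,1-dimethylallyl group on one of the two equivalent but-2-enyl-bearing ortho carbons, the blocked dienone persists as the stabilised enolised triketone, and the new quaternary centre forms without control (racemate).

Step 6
Reactants: 10 rac-2-[3,4-bis(pivaloyloxy)benzoyl]-4,6-di[(E)-but-2-enyl]-3,5-dihydroxy-6-(2-methylbut-3-en-2-yl)cyclohexa-2,4-dien-1-one
Product: 11 (6S)-2-[3,4-bis(pivaloyloxy)benzoyl]-4,6-di[(E)-but-2-enyl]-3,5-dihydroxy-6-(2-methylbut-3-en-2-yl)cyclohexa-2,4-dien-1-one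
Conditions: preparative SFC on an immobilised polysaccharide chiral phase (e.g. Chiralpak IC), CO2/MeOH + 0.1 % HCO2H, 35 °C
Reagents that add atoms: none
Why: Resolution by chromatography on a chiral stationary phase selects the (6S)-enantiomer (assignment by ECD or X-ray analysis of a heavy-atom derivative), which is configurationally stable because the quaternary centre has no epimerisable hydrogen.

Step 7
Reactants: 11 (6S)-2-[3,4-bis(pivaloyloxy)benzoyl]-4,6-di[(E)-but-2-enyl]-3,5-dihydroxy-6-(2-methylbut-3-en-2-yl)cyclohexa-2,4-dien-1-one; 12 allyl phenyl sulfone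
Product: 13 (1S,5S,7R)-7-allyl-3-[3,4-bis(pivaloyloxy)benzoyl]-1,5-di[(E)-but-2-enyl]-4-hydroxy-8,8-dimethylbicyclo[3.3.1]non-3-ene-2,9-dione (allyl exo)
Conditions: Cp2Fe (10 mol %), DBU (1.0 equiv), 12 (5 equiv), n-Bu4NBF4 (0.1 M), MeCN, 50 °C, undivided cell, RVC anode, Pt cathode, constant current (3 mA), Ar
Reagents that add atoms: none
Why: Proposed new method: anodically regenerated ferrocenium should oxidise the amidinium enolate of 11 to a radical delocalised over the tricarbonyl, whose C5 terminus adds to the unsubstituted vinyl CH2 (C5–C6), after which the secondary C7 radical adds to allyl phenyl sulfone and expels PhSO2• (C7–C1′), which ferrocene or the cathode returns to sulfinate, so the cascade is redox-neutral overall. The closest known reaction types are ferrocene-mediated anodic and Mn(III)-mediated oxidative radical cyclisations of 1,3-dicarbonyl enolates and radical allylation with allyl sulfones. Ring B (C1, C8, C7, C6, C5, C9) closes in the 6-endo-trig mode, the usual mode when a carbonyl carbon (here C9) lies inside the forming ring, and the 5-exo position C7 is neopentyl. C5 is controlled by C1, because the C8–C7–C6 tether can bridge only the ring face on which C8 already sits, and C7 is controlled by the finished bicycle, whose C2–C3–C4 bridge shields the endo lobe so that the sulfone is met on the exo face. The step needs reaction at C5 not C3, at the vinyl group not the but-2-enyl groups, and allyl transfer faster than ring reopening or hydrogen abstraction; these are secured by the aroyl group (C3 hindered and more delocalised), by but-2-enyl groups that lack a free CH2 terminus and a tertiary-radical outlet while the gem-dimethyl group favours the reactive vinyl rotamer, and by excess sulfone in acetonitrile, a poor hydrogen donor.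

Step 8
Reactants: 13 (1S,5S,7R)-7-allyl-3-[3,4-bis(pivaloyloxy)benzoyl]-1,5-di[(E)-but-2-enyl]-4-hydroxy-8,8-dimethylbicyclo[3.3.1]non-3-ene-2,9-dione; 14 2-methyl-2-butene
Product: 15 (1S,5S,7R)-3-[3,4-bis(pivaloyloxy)benzoyl]-4-hydroxy-8,8-dimethyl-1,5,7-tris(3-methylbut-2-enyl)bicyclo[3.3.1]non-3-ene-2,9-dione (aristophenone A dipivalate)
Conditions: Hoveyda–Grubbs II (3 × 5 mol %), 14/CH2Cl2 (1:1), 40 °C, sealed tube
Reagents that add atoms: none
Why: In this olefin cross-metathesis the terminal allyl and the internal but-2-enyl groups should exchange their outer alkylidene for the isopropylidene unit of 2-methyl-2-butene, and the trisubstituted prenyl groups formed are too hindered to react further, with no stereocentre touched.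

Step 9
Reactants: 15 (1S,5S,7R)-3-[3,4-bis(pivaloyloxy)benzoyl]-4-hydroxy-8,8-dimethyl-1,5,7-tris(3-methylbut-2-enyl)bicyclo[3.3.1]non-3-ene-2,9-dione
Product: 16 aristophenone A
Conditions: K2CO3 (5 equiv), degassed MeOH, 0 °C → rt, Ar; then cold 0.5 M HCl to pH 3
Reagents that add atoms: none
Why: Carbonate-mediated transesterification should remove both aryl pivalates while the acidic trione is shielded as its enolate and the prenyl groups are inert to base, and the brief cold acidification is too mild for prenyl–enol cyclisation.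

Compound list
1 | 3,4-dihydroxybenzoic acid | O=C(O)c1ccc(O)c(O)c1 | starting material
2 | 3,4-bis(pivaloyloxy)benzoic acid | CC(C)(C)C(=O)Oc1ccc(C(=O)O)cc1OC(=O)C(C)(C)C | intermediate
3 | phloroglucinol | Oc1cc(O)cc(O)c1 | starting material
4 | 3,4-bis(pivaloyloxy)benzoyl chloride (not isolated) | CC(C)(C)C(=O)Oc1ccc(C(=O)Cl)cc1OC(=O)C(C)(C)C | intermediate
5 | [3,4-bis(pivaloyloxy)phenyl](2,4,6-trihydroxyphenyl)methanone | CC(C)(C)C(=O)Oc1ccc(C(=O)c2c(O)cc(O)cc2O)cc1OC(=O)C(C)(C)C | intermediate
6 | (E)-1-bromobut-2-ene (crotyl bromide) | C/C=C/CBr | starting material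
7 | {3,5-di[(E)-but-2-enyl]-2,4,6-trihydroxyphenyl}[3,4-bis(pivaloyloxy)phenyl]methanone | C/C=C/Cc1c(O)c(C/C=C/C)c(O)c(C(=O)c2ccc(OC(=O)C(C)(C)C)c(OC(=O)C(C)(C)C)c2)c1O | intermediate
8 | 3-methylbut-2-en-1-ol (prenol) | CC(C)=CCO | starting material
9 | {3,5-di[(E)-but-2-enyl]-2,6-dihydroxy-4-[(3-methylbut-2-enyl)oxy]phenyl}[3,4-bis(pivaloyloxy)phenyl]methanone | C/C=C/Cc1c(O)c(C(=O)c2ccc(OC(=O)C(C)(C)C)c(OC(=O)C(C)(C)C)c2)c(O)c(C/C=C/C)c1OCC=C(C)C | intermediate
10 | rac-2-[3,4-bis(pivaloyloxy)benzoyl]-4,6-di[(E)-but-2-enyl]-3,5-dihydroxy-6-(2-methylbut-3-en-2-yl)cyclohexa-2,4-dien-1-one (racemic at C6) | C=CC(C)(C)C1(C/C=C/C)C(=O)C(C(=O)c2ccc(OC(=O)C(C)(C)C)c(OC(=O)C(C)(C)C)c2)=C(O)C(C/C=C/C)=C1O | intermediate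
11 | (6S)-2-[3,4-bis(pivaloyloxy)benzoyl]-4,6-di[(E)-but-2-enyl]-3,5-dihydroxy-6-(2-methylbut-3-en-2-yl)cyclohexa-2,4-dien-1-one | C=CC(C)(C)[C@]1(C/C=C/C)C(=O)C(C(=O)c2ccc(OC(=O)C(C)(C)C)c(OC(=O)C(C)(C)C)c2)=C(O)C(C/C=C/C)=C1O | intermediate
12 | allyl phenyl sulfone | C=CCS(=O)(=O)c1ccccc1 | starting material
13 | (1S,5S,7R)-7-allyl-3-[3,4-bis(pivaloyloxy)benzoyl]-1,5-di[(E)-but-2-enyl]-4-hydroxy-8,8-dimethylbicyclo[3.3.1]non-3-ene-2,9-dione (allyl exo) | C=CC[C@@H]1C[C@]2(C/C=C/C)C(=O)[C@@](C/C=C/C)(C(=O)C(C(=O)c3ccc(OC(=O)C(C)(C)C)c(OC(=O)C(C)(C)C)c3)=C2O)C1(C)C | intermediate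
14 | 2-methyl-2-butene | CC=C(C)C | starting material
15 | (1S,5S,7R)-3-[3,4-bis(pivaloyloxy)benzoyl]-4-hydroxy-8,8-dimethyl-1,5,7-tris(3-methylbut-2-enyl)bicyclo[3.3.1]non-3-ene-2,9-dione | CC(C)=CC[C@@H]1C[C@]2(CC=C(C)C)C(=O)[C@@](CC=C(C)C)(C(=O)C(C(=O)c3ccc(OC(=O)C(C)(C)C)c(OC(=O)C(C)(C)C)c3)=C2O)C1(C)C | intermediate
16 | aristophenone A, (1S,5S,7R)-3-(3,4-dihydroxybenzoyl)-4-hydroxy-8,8-dimethyl-1,5,7-tris(3-methylbut-2-enyl)bicyclo[3.3.1]non-3-ene-2,9-dione | CC(C)=CC[C@@H]1C[C@]2(CC=C(C)C)C(=O)[C@@](CC=C(C)C)(C(=O)C(C(=O)c3ccc(O)c(O)c3)=C2O)C1(C)C | target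

Total step count: 9. Longest linear sequence: 9 steps (1 → 16).

Steps most likely to fail

Step 7 (labelled). The ring closure may be reversible or may engage a but-2-enyl group, and allyl transfer to the hindered C7 radical may be too slow, so that the radical is reduced or reopens. The fallback sets out from 11 and returns at 13, using known reaction types only. Iodination of the enol carbon C4 of 11 (N-iodosuccinimide, CH2Cl2, 0 °C) should give the α-iodo trione F1. An iodine-atom-transfer radical cyclisation (Et3B/air, benzene, rt) should then give the 7-iodo bicycle F2; the cyclised C7 radical is quenched at once by iodine transfer from F1. Keck allylation of F2 (allyltributylstannane, AIBN, benzene, 80 °C) passes through the same C7 radical and should deliver the exo-allyl compound 13.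

Step 5. At the temperature the rearrangement needs, the prenyl ether may ionise to linear C-prenyl products, or the new 1,1-dimethylallyl group may migrate on by a Cope shift. The fallback sets out from 7 and returns at 10 through a chelation-accelerated Claisen rearrangement at lower temperature. Silylation of the 4-OH of 7 (TBSOTf, 2,6-lutidine, CH2Cl2, −78 °C) should give the 4-O-TBS ether F3. O-Prenylation of one of the two equivalent chelated hydroxyls (prenyl bromide, K2CO3, DMF, rt) should give the 2-O-prenyl ether F4. Eu(fod)3 (10 mol %, CHCl3, 50 °C) binds the ketone and the neighbouring ether oxygen and should promote the [3,3] shift to the silyl enol ether F5 of 10. Buffered desilylation (HF·pyridine, THF, 0 °C) then gives 10.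

Step 3. O-Alkylation, over-alkylation to gem-dialkyl dienones and SN2′ attack may erode regiocontrol. The fallback sets out from 5 and returns at 7 by a Tsuji–Trost C-allylation under neutral conditions (Pd(PPh3)4, (E)-but-2-enyl methyl carbonate, THF, rt), in which the soft ring carbon attacks the less hindered terminus of the π-crotyl complex; no new compound is made (F0).

Further compounds
F1 | step 7 | 2-[3,4-bis(pivaloyloxy)benzoyl]-4,6-di[(E)-but-2-enyl]-3-hydroxy-4-iodo-6-(2-methylbut-3-en-2-yl)cyclohex-2-ene-1,5-dione (C6 as in 11, C4 epimers) | C=CC(C)(C)[C@]1(C/C=C/C)C(=O)C(C(=O)c2ccc(OC(=O)C(C)(C)C)c(OC(=O)C(C)(C)C)c2)=C(O)C(I)(C/C=C/C)C1=O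
F2 | step 7 | 3-[3,4-bis(pivaloyloxy)benzoyl]-1,5-di[(E)-but-2-enyl]-4-hydroxy-7-iodo-8,8-dimethylbicyclo[3.3.1]non-3-ene-2,9-dione (C1 and C5 as in 13, C7 epimers) | IC1C[C@]2(C/C=C/C)C(=O)[C@@](C/C=C/C)(C(=O)C(C(=O)c3ccc(OC(=O)C(C)(C)C)c(OC(=O)C(C)(C)C)c3)=C2O)C1(C)C
F3 | step 5 | {3,5-di[(E)-but-2-enyl]-4-(tert-butyldimethylsilyloxy)-2,6-dihydroxyphenyl}[3,4-bis(pivaloyloxy)phenyl]methanone | C/C=C/Cc1c(O)c(C(=O)c2ccc(OC(=O)C(C)(C)C)c(OC(=O)C(C)(C)C)c2)c(O)c(C/C=C/C)c1O[Si](C)(C)C(C)(C)C
F4 | step 5 | {3,5-di[(E)-but-2-enyl]-4-(tert-butyldimethylsilyloxy)-2-hydroxy-6-[(3-methylbut-2-enyl)oxy]phenyl}[3,4-bis(pivaloyloxy)phenyl]methanone | C/C=C/Cc1c(OCC=C(C)C)c(C(=O)c2ccc(OC(=O)C(C)(C)C)c(OC(=O)C(C)(C)C)c2)c(O)c(C/C=C/C)c1O[Si](C)(C)C(C)(C)C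
F5 | step 5 | rac-2-[3,4-bis(pivaloyloxy)benzoyl]-4,6-di[(E)-but-2-enyl]-5-(tert-butyldimethylsilyloxy)-3-hydroxy-6-(2-methylbut-3-en-2-yl)cyclohexa-2,4-dien-1-one | C=CC(C)(C)C1(C/C=C/C)C(=O)C(C(=O)c2ccc(OC(=O)C(C)(C)C)c(OC(=O)C(C)(C)C)c2)=C(O)C(C/C=C/C)=C1O[Si](C)(C)C(C)(C)C
F0 | step 3 | none | none
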